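**Analysis of the target**

Hansfordiol D (24) is an acyclic lipid phenol: a benzene-1,3-diol ring whose C5 carries an unbranched seventeen-carbon chain, numbered here C1' (benzylic) to C17' (methyl). C1'–C7' are methylenes, C8'=C9' and C11'=C12' are both Z and are separated only by the doubly allylic methylene C10', C13'–C15' are methylenes again, and C16' is a secondary carbinol. C16' (S) is the only stereocentre; it lies four bonds beyond the nearer alkene and far from the ring, so nothing in the molecule can control it and it has to be brought in ready-made. The sensitive parts are the electron-rich resorcinol (easily oxidized, nucleophilic at C2, C4 and C6, with two acidic hydroxyls that destroy organometallic reagents) and the skipped diene (autoxidation through C10', migration into conjugation under base, and Z to E isomerization). The difficulty is one of purity rather than complexity: geometric isomers of a skipped diene in a long lipid chain cannot realistically be separated from the target, so each alkene must come from a reaction whose mechanism allows only Z, and the three hydroxyls must be masked without a long detour. The plan rests on the position of C11'=C12': on one side it meets C13', the start of a saturated arm (C13'–C17') whose only function is the protected C16' carbinol, and on the other side C10', which becomes a reactive propargylic carbon once C8'=C9' is held back as the alkyne C8'≡C9'. The two carbons C11' and C12' can then be supplied by acetylene, inserted between an alkylcopper nucleophile and a propargylic electrophile.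

**Retrosynthetic reasoning**

24 to 23. The three O–H bonds are unmasked last, so the three O–Si bonds are cut first and lead back to the tris-silyl ether 23. The acidic hydrogens would quench every organometallic used earlier, and silyl ethers on all three oxygens allow one final fluoride-induced desilylation that the skipped diene tolerates.

23 to 22. C8'=C9' is traced to the alkyne C8'≡C9' of enyne 22. It is this alkene and not C11'=C12' that is kept as an alkyne because the triple bond makes C10' propargylic and therefore a good electrophilic carbon for the key step, and syn delivery of hydrogen to a disubstituted alkyne is the most dependable source of a Z-alkene. The forward reaction must stop after one equivalent and leave C11'=C12' alone.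

22 to 7, 18 and 17. This is the key disconnection: C12'–C13' and C10'–C11' are cut together. The excised two-carbon unit C11'–C12' is acetylene 18; what remains is the alkyl nucleophile 19 (from iodide 7, carried on as cuprate 20 and then alkenylcuprate 21) and the propargylic bromide 17. Cutting on both sides of the sp2 carbons means the alkene geometry is created by syn addition instead of being inherited, and the skeleton falls into a C5 piece, a C2 piece and a C10-aryl piece. The stereocentre stays in a small saturated fragment with no other reactive group. The forward reaction has to add once, add syn, and alkylate at C10' rather than at C8'.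

7 to 1 and 2. The C–I bond of 7 comes from the primary alcohol 6, the C13'–O bond from anti-Markovnikov hydroboration of the terminal alkene in 4 (through borane 5), the silyl ether from alcohol 3, and the C14'–C15' bond from opening of epoxide 1 by the vinyl Grignard reagent 2. C16' is bought in 1 and never becomes a reaction centre.

17 to 9 and 13. The C–Br bond of 17 comes from alcohol 16, which is released from the acetal 15. The aryl–C1' bond of 15 is then cut as an sp2–sp3 coupling between aryl bromide 9 and the alkylborane 14 made from terminal alkene 13. This bond is the only link between the purchasable ring and the chain. Forming it by a B-alkyl coupling brings in C1'–C7' already saturated, so no hydrogenation is needed that would endanger C8'≡C9', and the strongly basic acetylide chemistry is finished before the aryl silyl ethers enter.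

13 to 10 and 11; 9 to 8. The C7'–C8' bond of 13 is made by alkylating the lithium acetylide 12, derived from the protected propargyl alcohol 11, with bromide 10. The arene 9 is the bis-silyl ether of 8. Triisopropylsilyl groups are chosen for the phenols because aryl silyl ethers are cleaved by aqueous base and the coupling that gives 15 uses such a base; the bulkier group should survive it and still leave with fluoride at the end.

**Alternatives that were turned down**

Alternative 1: The arene is built instead of bought. The ring bond next to the chain-bearing carbon is cut, tracing the ring to the open-chain diketo-dioxinone A1, which already carries the whole chain with both Z-alkenes and the silylated C16' carbinol on its terminal ketone. In the forward key step a mild amine base triggers aldol attack of the dioxinone α-carbon on the chain-bearing ketone, and dehydration aromatizes the ring to the acetonide-masked resorcylate A2.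
- In its favour: it is biomimetic, needs no transition metal, its regiochemistry is inherent, and the phenols need no protecting groups until the ring exists. On that last point it is stronger than the chosen route.
- Against it: A2 has one carbon too many, so the masked carboxyl must be released and removed by decarboxylation, and what results is the ring of 8, which is sold. The diene chain must first be made as an acid derivative by other chemistry, so the Z-alkene problem is moved, not solved. That chain then has to pass two enolate acylations under strong base, where the C10' hydrogens invite isomerization.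
- Comparison: the chosen route spends its key step on the alkene geometry and the fragment union, which are the real difficulties, and needs fewer steps after the chain is complete.

Alternative 2: Both alkenes are cut at once, C8'=C9' and C11'=C12', so that C9'–C11' come from the C3 bis-phosphonium salt A3, C1'–C8' from the arene aldehyde A4 and C12'–C17' from the carbinol aldehyde A5. In the forward key step A3 is doubly deprotonated with a strong non-nucleophilic amide base and treated with A4 and then A5 in one flask, giving the tris-silyl ether A6 by two Wittig olefinations.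
- In its favour: it is the shortest assembly conceivable, makes both alkenes in one operation, and avoids gaseous 18 and pyrophoric alkyllithium. On step count and operational simplicity it is stronger than the chosen route.
- Against it: the two ylide carbons of the bis-ylide are identical, so the first aldehyde cannot be made to react only once. The outcome is statistical, with the two symmetrical double-olefination products beside A6, all of similar polarity. Z selectivity of an unstabilized ylide is high but not complete, and two olefinations compound the E content into isomers inseparable from A6. The mono-olefinated ylide also has acidic, doubly activated C10' hydrogens next to the new alkene.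
- Comparison: the chosen route joins its three components in a fixed order because 21 is a nucleophile and 17 an electrophile, and its C11'=C12' geometry follows from a syn addition and not from a kinetic preference.

Alternative 3: Two ring bonds of the arene are cut, dividing it into a four-carbon and a two-carbon piece: the chain-bearing cyclobutenone A7 and the silyloxyacetylene A8. In the forward key step heating opens A7 to a vinylketene, which adds A8 in a [2+2] manner; a second four-electron ring opening, six-electron electrocyclization and tautomerization give the mono-silylated resorcinol A9 (Danheiser benzannulation).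
- In its favour: it is regiospecific, thermal and neutral, and delivers the two phenols differentiated.
- Against it: differentiated phenols are of no use for a symmetrical resorcinol. A7 must be made on the fully unsaturated chain, normally by a ketene cycloaddition to a terminal alkyne, where the two chain alkenes are competing partners. Prolonged heating of a skipped diene invites isomerization. As in alternative 1, a purchasable ring is built and the alkenes must come from elsewhere.
- Comparison: the chosen route is shorter from the same starting arene 8 and keeps the diene away from heat.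

Key step: step 10

Remark: the acetal carbon of the tetrahydropyranyl group in 11–15 is racemic; it is removed in step 8, before any chiral fragment is attached, so no diastereomers arise.

**Route**

Step 1
Reactants: 1 (S)-propylene oxide; 2 vinylmagnesium bromide
Product: 3 (S)-pent-4-en-2-ol
Conditions: CuI (10 mol%), THF, −30 → 0 °C; aqueous work-up
Reagents that add atoms: none
Why: Copper-catalysed Grignard opening of a terminal epoxide; the vinyl nucleophile attacks the unsubstituted CH2 carbon in an SN2 manner, so C16' is not a reaction centre and keeps the S configuration of 1. The volatile alcohol is carried on as a concentrated solution.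

Step 2
Reactants: 3 (S)-pent-4-en-2-ol
Product: 4 (S)-tert-butyldimethyl(pent-4-en-2-yloxy)silane
Conditions: TBSCl, imidazole, DMF, 0 °C → rt
Reagents that add atoms: tert-butyldimethylsilyl chloride (TBSCl), CC(C)(C)[Si](C)(C)Cl
Why: Standard imidazole-promoted silylation of a secondary alcohol; the ether removes the acidic hydrogen for the later lithium and copper chemistry and does not touch the stereocentre.

Step 3
Reactants: 4 (S)-tert-butyldimethyl(pent-4-en-2-yloxy)silane
Product: 6 (S)-4-(tert-butyldimethylsilyloxy)pentan-1-ol, via B-alkyl-9-BBN 5 (not isolated)
Conditions: 9-BBN, THF, 0 °C → rt; then NaOH, H2O2, H2O, 0 °C → rt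
Reagents that add atoms: hydrogen peroxide, OO
Why: Brown hydroboration–oxidation; the bulky borane places boron on the terminal carbon C13' and alkaline peroxide replaces it by hydroxyl with the alkyl silyl ether intact.

Step 4
Reactants: 6 (S)-4-(tert-butyldimethylsilyloxy)pentan-1-ol
Product: 7 (S)-tert-butyl[(5-iodopentan-2-yl)oxy]dimethylsilane
Conditions: I2, PPh3, imidazole, CH2Cl2, 0 °C → rt
Reagents that add atoms: iodine, II
Why: Appel-type iodination of a primary alcohol through an alkoxyphosphonium ion; imidazole buffers the acid so the secondary silyl ether survives.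

Step 5
Reactants: 8 5-bromoresorcinol
Product: 9 1-bromo-3,5-bis(triisopropylsilyloxy)benzene
Conditions: TIPSCl, imidazole, DMF, rt
Reagents that add atoms: triisopropylsilyl chloride (TIPSCl), CC(C)[Si](Cl)(C(C)C)C(C)C
Why: Silylation of both phenols; the triisopropylsilyl ethers should withstand the aqueous base of step 7, mask the acidic hydrogens for step 10 and still leave readily with fluoride.

Step 6
Reactants: 10 7-bromohept-1-ene; 11 2-(prop-2-yn-1-yloxy)tetrahydro-2H-pyran
Product: 13 2-(dec-9-en-2-yn-1-yloxy)tetrahydro-2H-pyran, via lithium acetylide 12 (not isolated)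
Conditions: n-BuLi, THF, −78 °C; then 10, DMPU, −78 °C → rt
Reagents that add atoms: none
Why: Alkylation of a lithium acetylide with a primary bromide (SN2) in a dipolar cosolvent forms C7'–C8'; the terminal alkene and the acetal are inert.

Step 7
Reactants: 13 2-(dec-9-en-2-yn-1-yloxy)tetrahydro-2H-pyran; 9 1-bromo-3,5-bis(triisopropylsilyloxy)benzene
Product: 15 2-({10-[3,5-bis(triisopropylsilyloxy)phenyl]dec-2-yn-1-yl}oxy)tetrahydro-2H-pyran, via B-alkyl-9-BBN 14 (not isolated)
Conditions: 9-BBN, THF, 0 °C → rt; then 9, Pd(dppf)Cl2 (3 mol%), K3PO4 (aq.), DMF, 50 °C
Reagents that add atoms: none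
Why: 9-BBN hydroborates a terminal alkene much faster than an internal alkyne, and the resulting primary alkylborane undergoes B-alkyl Suzuki–Miyaura coupling with the aryl bromide at zerovalent palladium, forming the aryl–C1' bond with C1'–C7' already saturated. The bulky aryl silyl ethers and the acetal should tolerate aqueous phosphate.

Step 8
Reactants: 15 2-({10-[3,5-bis(triisopropylsilyloxy)phenyl]dec-2-yn-1-yl}oxy)tetrahydro-2H-pyran
Product: 16 10-[3,5-bis(triisopropylsilyloxy)phenyl]dec-2-yn-1-ol
Conditions: PPTS (cat.), MeOH/CH2Cl2, 40 °C
Reagents that add atoms: none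
Why: Acid-catalysed transacetalization to methanol releases the propargylic alcohol; aryl triisopropylsilyl ethers are stable to this weak acid.

Step 9
Reactants: 16 10-[3,5-bis(triisopropylsilyloxy)phenyl]dec-2-yn-1-ol
Product: 17 1-(10-bromodec-8-yn-1-yl)-3,5-bis(triisopropylsilyloxy)benzene
Conditions: CBr4, PPh3, CH2Cl2, 0 °C
Reagents that add atoms: carbon tetrabromide, BrC(Br)(Br)Br
Why: Appel bromination of a primary propargylic alcohol by SN2 displacement of the alkoxyphosphonium ion under neutral conditions; the bromide is used promptly in step 10.

Step 10
Reactants: 7 (S)-tert-butyl[(5-iodopentan-2-yl)oxy]dimethylsilane (two equivalents); 18 acetylene; 17 1-(10-bromodec-8-yn-1-yl)-3,5-bis(triisopropylsilyloxy)benzene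
Product: 22 tert-butyl({(2S,6Z)-17-[3,5-bis(triisopropylsilyloxy)phenyl]heptadec-6-en-9-yn-2-yl}oxy)dimethylsilane, via alkyllithium 19 (not isolated), via lithium dialkylcuprate 20 (not isolated), via lithium dialkenylcuprate 21 (not isolated)
Conditions: t-BuLi, Et2O/pentane, −78 °C; CuBr·SMe2, Et2O, −40 °C; 18 (two equivalents per copper), −50 → −25 °C; then 17, THF, −40 → 0 °C; aqueous NH4Cl
Reagents that add atoms: none
Why: Iodine–lithium exchange with two equivalents of t-BuLi gives alkyllithium 19, two of which combine with CuBr·SMe2 to the lithium dialkylcuprate 20. The monovalent copper centre of 20 binds acetylene and delivers an alkyl group and copper to the same face of the triple bond (syn carbocupration), which forms C12'–C13' and gives 21 with chain and copper cis on the new double bond. 21 then attacks the primary propargylic carbon C10' of 17 (oxidative addition to a short-lived trivalent copper species, then reductive elimination with retention at the sp2 carbon), which forms C10'–C11' and fixes the Z geometry of C11'=C12'. The closest known reaction type is the Normant carbocupration of acetylene by lithium dialkylcuprates followed by alkylation of the (Z)-alkenylcuprate with a 1-bromo-2-alkyne. No ring is closed and no stereocentre is created; C16' is a spectator, and the only stereochemical element formed, the Z alkene, is dictated by the syn addition and the stereoretentive coupling. The step needs a single insertion of acetylene, which the measured amount of 18 and a temperature kept below −25 °C should secure, because alkenylcuprates add to a further acetylene only on warming. It also needs direct substitution rather than SN2' attack leading to an allene, which is favoured because C10' is an unhindered primary carbon whereas the remote alkyne carbon C8' carries the long alkyl chain. The silyl ethers are inert to the cuprate; only one of the two alkenyl ligands is counted on, so 7 is used in twofold amount relative to 17 and the unused ligand is protonated on work-up.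

Step 11
Reactants: 22 tert-butyl({(2S,6Z)-17-[3,5-bis(triisopropylsilyloxy)phenyl]heptadec-6-en-9-yn-2-yl}oxy)dimethylsilane
Product: 23 tert-butyl({(2S,6Z,9Z)-17-[3,5-bis(triisopropylsilyloxy)phenyl]heptadeca-6,9-dien-2-yl}oxy)dimethylsilane
Conditions: H2 (1 atm, one equivalent), Pd/CaCO3 poisoned with Pb(OAc)2, quinoline, EtOAc, rt
Reagents that add atoms: none
Why: Lindlar semihydrogenation; both hydrogens are delivered from the poisoned palladium surface to one face of the alkyne, giving the Z alkene C8'=C9', and the alkyne binds far more strongly than the existing disubstituted alkene, so uptake should stop at the diene.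

Step 12
Reactants: 23 tert-butyl({(2S,6Z,9Z)-17-[3,5-bis(triisopropylsilyloxy)phenyl]heptadeca-6,9-dien-2-yl}oxy)dimethylsilane
Product: 24 Hansfordiol D, 5-[(8Z,11Z,16S)-16-hydroxyheptadeca-8,11-dien-1-yl]benzene-1,3-diol
Conditions: Bu4NF, THF, 0 °C → rt, under argon; aqueous work-up
Reagents that add atoms: none
Why: Fluoride-induced desilylation driven by the strong Si–F bond removes the two aryl silyl groups quickly and the secondary alkyl silyl group more slowly; neither the skipped diene nor C16' is affected, and air is excluded because the intermediate resorcinolate is oxidizable.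

**Compound list**

1 | (S)-propylene oxide | C[C@H]1CO1 | starting material
2 | vinylmagnesium bromide | C=C[Mg]Br | starting material
3 | (S)-pent-4-en-2-ol | C[C@H](O)CC=C | intermediate
4 | (S)-tert-butyldimethyl(pent-4-en-2-yloxy)silane | C[C@H](O[Si](C)(C)C(C)(C)C)CC=C | intermediate
5 | 9-[(4S)-4-(tert-butyldimethylsilyloxy)pentyl]-9-borabicyclo[3.3.1]nonane | C[C@H](O[Si](C)(C)C(C)(C)C)CCCB1C2CCCC1CCC2 | intermediate (not isolated)
6 | (S)-4-(tert-butyldimethylsilyloxy)pentan-1-ol | C[C@H](O[Si](C)(C)C(C)(C)C)CCCO | intermediate
7 | (S)-tert-butyl[(5-iodopentan-2-yl)oxy]dimethylsilane | C[C@H](O[Si](C)(C)C(C)(C)C)CCCI | intermediate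
8 | 5-bromoresorcinol | Oc1cc(O)cc(Br)c1 | starting material
9 | 1-bromo-3,5-bis(triisopropylsilyloxy)benzene | Brc1cc(O[Si](C(C)C)(C(C)C)C(C)C)cc(O[Si](C(C)C)(C(C)C)C(C)C)c1 | intermediate
10 | 7-bromohept-1-ene | C=CCCCCCBr | starting material
11 | 2-(prop-2-yn-1-yloxy)tetrahydro-2H-pyran (racemic) | C#CCOC1CCCCO1 | starting material
12 | [3-(tetrahydro-2H-pyran-2-yloxy)prop-1-yn-1-yl]lithium | [Li]C#CCOC1CCCCO1 | intermediate (not isolated)
13 | 2-(dec-9-en-2-yn-1-yloxy)tetrahydro-2H-pyran | C=CCCCCCC#CCOC1CCCCO1 | intermediate
14 | 9-[10-(tetrahydro-2H-pyran-2-yloxy)dec-8-yn-1-yl]-9-borabicyclo[3.3.1]nonane | B1(CCCCCCCC#CCOC3CCCCO3)C2CCCC1CCC2 | intermediate (not isolated)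
15 | 2-({10-[3,5-bis(triisopropylsilyloxy)phenyl]dec-2-yn-1-yl}oxy)tetrahydro-2H-pyran | CC(C)[Si](C(C)C)(C(C)C)Oc1cc(CCCCCCCC#CCOC2CCCCO2)cc(O[Si](C(C)C)(C(C)C)C(C)C)c1 | intermediate
16 | 10-[3,5-bis(triisopropylsilyloxy)phenyl]dec-2-yn-1-ol | OCC#CCCCCCCCc1cc(O[Si](C(C)C)(C(C)C)C(C)C)cc(O[Si](C(C)C)(C(C)C)C(C)C)c1 | intermediate
17 | 1-(10-bromodec-8-yn-1-yl)-3,5-bis(triisopropylsilyloxy)benzene | BrCC#CCCCCCCCc1cc(O[Si](C(C)C)(C(C)C)C(C)C)cc(O[Si](C(C)C)(C(C)C)C(C)C)c1 | intermediate
18 | acetylene | C#C | starting material
19 | [(4S)-4-(tert-butyldimethylsilyloxy)pentyl]lithium | [Li]CCC[C@H](C)O[Si](C)(C)C(C)(C)C | intermediate (not isolated)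
20 | lithium bis[(4S)-4-(tert-butyldimethylsilyloxy)pentyl]cuprate | [Li+].CC(C)(C)[Si](C)(C)O[C@@H](C)CCC[Cu-]CCC[C@H](C)O[Si](C)(C)C(C)(C)C | intermediate (not isolated)
21 | lithium bis[(1Z,6S)-6-(tert-butyldimethylsilyloxy)hept-1-en-1-yl]cuprate | [Li+].CC(C)(C)[Si](C)(C)O[C@@H](C)CCC/C=C\[Cu-]/C=C\CCC[C@H](C)O[Si](C)(C)C(C)(C)C | intermediate (not isolated)
22 | tert-butyl({(2S,6Z)-17-[3,5-bis(triisopropylsilyloxy)phenyl]heptadec-6-en-9-yn-2-yl}oxy)dimethylsilane | C[C@H](O[Si](C)(C)C(C)(C)C)CCC/C=C\CC#CCCCCCCCc1cc(O[Si](C(C)C)(C(C)C)C(C)C)cc(O[Si](C(C)C)(C(C)C)C(C)C)c1 | intermediate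
23 | tert-butyl({(2S,6Z,9Z)-17-[3,5-bis(triisopropylsilyloxy)phenyl]heptadeca-6,9-dien-2-yl}oxy)dimethylsilane | C[C@H](O[Si](C)(C)C(C)(C)C)CCC/C=C\C/C=C\CCCCCCCc1cc(O[Si](C(C)C)(C(C)C)C(C)C)cc(O[Si](C(C)C)(C(C)C)C(C)C)c1 | intermediate
24 | Hansfordiol D, 5-[(8Z,11Z,16S)-16-hydroxyheptadeca-8,11-dien-1-yl]benzene-1,3-diol | C[C@H](O)CCC/C=C\C/C=C\CCCCCCCc1cc(O)cc(O)c1 | target

**Step count and weak points**

Total step count: 12. Longest linear sequence: 7 steps (steps 1–4 and 10–12 from 1, or steps 6–12 from 10 and 11).

Step 10 (key step). Several processes could spoil it:
- attack of the alkenylcuprate at the remote alkyne carbon C8' (SN2' pathway), giving an allene in place of the skipped enyne;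
- a second insertion of acetylene into 21 if the temperature rises or 18 is in excess;
- silyl migration from oxygen to carbon (retro-Brook) or Wurtz coupling in 19 if the alkyllithium warms before copper is added;
- incomplete transfer of the alkenyl ligand to 17.

Fallback: the acetylene insertion is abandoned and C11'=C12' is made by semihydrogenation. The fallback sets out from 7 and 17. Iodide 7 is alkylated with LiC≡CH·H2NCH2CH2NH2 in DMSO at rt to the terminal alkyne (S)-tert-butyl(hept-6-yn-2-yloxy)dimethylsilane F1. F1 is deprotonated with EtMgBr in THF to the alkynylmagnesium bromide F2, which is coupled with 17 under CuCl catalysis to the skipped diyne F3. Both triple bonds of F3 are then semihydrogenated with two equivalents of H2 over Pd/CaCO3 poisoned with Pb(OAc)2 and quinoline. The fallback comes back to the route at 23, so step 11 is absorbed.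

Step 7. Possible failures are competing hydroboration of the internal alkyne of 13, slow transmetalation with β-hydride elimination from the alkylpalladium intermediate, and loss of an aryl silyl group to the aqueous base. Fallback: the ring–chain bond is made at an sp carbon and saturated afterwards. The fallback sets out from 9. Sonogashira coupling of 9 with commercial hept-6-yn-1-ol (Pd(PPh3)2Cl2, CuI, Et3N, 60 °C) gives the arylalkynol F4. Hydrogenation over Pd/C in EtOAc gives 7-[3,5-bis(triisopropylsilyloxy)phenyl]heptan-1-ol F5. I2, PPh3 and imidazole convert F5 into the iodide F6. Alkylation of lithium acetylide 12 (from 11 and n-BuLi) with F6 in THF/DMPU comes back to the route at 15.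

Step 11. Possible failures are over-reduction past the diene, and reduction or Z to E isomerization of the existing C11'=C12' bond on the palladium surface; all would give impurities that cannot be separated from 23. Fallback: a stoichiometric hydroboration–protonolysis replaces catalytic hydrogenation. The fallback sets out from 22. Dicyclohexylborane in THF at 0 °C adds syn to the alkyne, which is much more reactive toward this hindered borane than the disubstituted alkene, giving the alkenylborane F7 (boron drawn at C9'; the C8' regioisomer leads to the same alkene). Protonolysis of the C–B bond with acetic acid proceeds with retention and comes back to the route at 23.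

**Further compounds**

F1 | step 10 | (S)-tert-butyl(hept-6-yn-2-yloxy)dimethylsilane | C[C@H](O[Si](C)(C)C(C)(C)C)CCCC#C
F2 | step 10 | [(6S)-6-(tert-butyldimethylsilyloxy)hept-1-yn-1-yl]magnesium bromide | C[C@H](O[Si](C)(C)C(C)(C)C)CCCC#C[Mg]Br
F3 | step 10 | tert-butyl({(2S)-17-[3,5-bis(triisopropylsilyloxy)phenyl]heptadeca-6,9-diyn-2-yl}oxy)dimethylsilane | C[C@H](O[Si](C)(C)C(C)(C)C)CCCC#CCC#CCCCCCCCc1cc(O[Si](C(C)C)(C(C)C)C(C)C)cc(O[Si](C(C)C)(C(C)C)C(C)C)c1
F4 | step 7 | 7-[3,5-bis(triisopropylsilyloxy)phenyl]hept-6-yn-1-ol | OCCCCCC#Cc1cc(O[Si](C(C)C)(C(C)C)C(C)C)cc(O[Si](C(C)C)(C(C)C)C(C)C)c1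
F5 | step 7 | 7-[3,5-bis(triisopropylsilyloxy)phenyl]heptan-1-ol | OCCCCCCCc1cc(O[Si](C(C)C)(C(C)C)C(C)C)cc(O[Si](C(C)C)(C(C)C)C(C)C)c1
F6 | step 7 | 1-(7-iodoheptyl)-3,5-bis(triisopropylsilyloxy)benzene | ICCCCCCCc1cc(O[Si](C(C)C)(C(C)C)C(C)C)cc(O[Si](C(C)C)(C(C)C)C(C)C)c1
F7 | step 11 | tert-butyl({(2S,6Z,9Z)-17-[3,5-bis(triisopropylsilyloxy)phenyl]-9-(dicyclohexylboranyl)heptadeca-6,9-dien-2-yl}oxy)dimethylsilane | C[C@H](O[Si](C)(C)C(C)(C)C)CCC/C=C\C/C(B(C1CCCCC1)C1CCCCC1)=C\CCCCCCCc1cc(O[Si](C(C)C)(C(C)C)C(C)C)cc(O[Si](C(C)C)(C(C)C)C(C)C)c1
A1 | alternative 1 | 6-[(12Z,15Z,20S)-20-(tert-butyldimethylsilyloxy)-2,4-dioxohenicosa-12,15-dien-1-yl]-2,2-dimethyl-4H-1,3-dioxin-4-one | CC1(C)OC(=O)C=C(CC(=O)CC(=O)CCCCCCC/C=C\C/C=C\CCC[C@H](C)O[Si](C)(C)C(C)(C)C)O1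
A2 | alternative 1 | 7-hydroxy-2,2-dimethyl-5-[(8Z,11Z,16S)-16-(tert-butyldimethylsilyloxy)heptadeca-8,11-dien-1-yl]-4H-benzo[d][1,3]dioxin-4-one | CC1(C)OC(=O)c2c(O1)cc(O)cc2CCCCCCC/C=C\C/C=C\CCC[C@H](C)O[Si](C)(C)C(C)(C)C
A3 | alternative 2 | propane-1,3-diylbis(triphenylphosphonium) dibromide | [Br-].[Br-].c1ccc(cc1)[P+](c1ccccc1)(c1ccccc1)CCC[P+](c1ccccc1)(c1ccccc1)c1ccccc1
A4 | alternative 2 | 8-[3,5-bis(tert-butyldimethylsilyloxy)phenyl]octanal | O=CCCCCCCCc1cc(O[Si](C)(C)C(C)(C)C)cc(O[Si](C)(C)C(C)(C)C)c1
A5 | alternative 2 | (S)-5-(tert-butyldimethylsilyloxy)hexanal | O=CCCC[C@H](C)O[Si](C)(C)C(C)(C)C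
A6 | alternative 2 | Hansfordiol D tris(tert-butyldimethylsilyl) ether | C[C@H](O[Si](C)(C)C(C)(C)C)CCC/C=C\C/C=C\CCCCCCCc1cc(O[Si](C)(C)C(C)(C)C)cc(O[Si](C)(C)C(C)(C)C)c1
A7 | alternative 3 | 3-[(8Z,11Z,16S)-16-(tert-butyldimethylsilyloxy)heptadeca-8,11-dien-1-yl]cyclobut-2-en-1-one | O=C1C=C(CCCCCCC/C=C\C/C=C\CCC[C@H](C)O[Si](C)(C)C(C)(C)C)C1
A8 | alternative 3 | (triisopropylsilyloxy)acetylene | C#CO[Si](C(C)C)(C(C)C)C(C)C
A9 | alternative 3 | 3-(triisopropylsilyloxy)-5-[(8Z,11Z,16S)-16-(tert-butyldimethylsilyloxy)heptadeca-8,11-dien-1-yl]phenol | Oc1cc(O[Si](C(C)C)(C(C)C)C(C)C)cc(CCCCCCC/C=C\C/C=C\CCC[C@H](C)O[Si](C)(C)C(C)(C)C)c1
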